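Take what became target out of what reacted and the leftover is the isomer of the product. It is a sliver near the noise, and it is what you are asked about.

| flask | substrate | reagent in the second phase | remark | time | volume of the second phase over the first |
|---|---|---|---|---|---|
| south-west | 0.016 M (fed, over 1.0 min) | 1 equiv | run made earlier |  |  |
| south-east | 0.088 M (fed, over 1.0 min) | 1 equiv | run made earlier |  |  |
| north-east | 0.10 M (fed, over 1.0 min) | 0.57 equiv | run made earlier |  |  |
| alpha | 0.030 M | 0.250 equiv | everything together at the start | 4.0 min | 1.0 |
| beta | 0.10 M (fed, over 1.0 min) | 1.00 equiv |  | 4.0 min | 1.0 |

| run | time / s | target / % | isomer of the product / % |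
|---|---|---|---|
| south-west | 10.0 | 0 | 0.2 |
| south-west | 25.0 | 0 | 0 |
| south-west | 40.0 | 0 | 0 |
| south-west | 60.0 | 0.3 | 0 |
| south-west | 90.0 | 0.5 | 0.3 |
| south-west | 120 | 2.0 | 0 |
| south-east | 10.0 | 0 | 0 |
| south-east | 15.0 | 0 | 0 |
| south-east | 25.0 | 0.3 | 0.2 |
| south-east | 40.0 | 1.0 | 0 |
| south-east | 80.0 | 4.1 | 0.1 |
| south-east | 120 | 7.1 | 1.5 |
| north-east | 10.0 | 0 | 0.3 |
| north-east | 30.0 | 0.2 | 0 |
| north-east | 60.0 | 1.0 | 0.4 |
| north-east | 80.0 | 2.7 | 0.1 |
| north-east | 120 | 4.5 | 0.6 |

(scatter of a reading: 0.3 percentage points)

- in the second phase: reagent in the second phase; everything else is in the first
- charges count per volume of the first phase; a concentration in a rate is the amount of a species over the volume of its own phase; every rate counts per litre of the first phase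
- the earlier runs hold the two phases in the same ratio of volumes as the flask asked about
- where the amount of substrate changes, what is given in equivalents or mol% on it follows
- percentages count the whole charge, also what has not yet gone in

* the winner by share of target in all that became target or isomer of the product; "neither" if no more than 2 percentage points parts them (alpha / beta / neither)
* share of target in all that became target or isomer of the product, alpha
* share of target in all that became target or isomer of the product, beta

So carry one quantity, isomer of the product over target in one flask at one time. Pool the last readings of the south-east and north-east runs, at 120 s and 120 s. The isomer of the product sums to 2.1 percentage points and target to 12 points, which gives 0.181, the isomer ratio. You can also pool the 9 earlier readings of those two runs, which are different readings. There the isomer of the product sums to 1.1 points and target to 9.3 points, which gives 0.118.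

The two ways part, so find the cheat. The early isomer sum carries a scatter of 0.9 points on its 1.1 points, while the late sum carries 0.42 points on its 2.1 points, so the late sum stands further above its noise. The early way is the one that cheats, and you keep 0.181.

Does reagent move the ratio? The south-east run alone reads 0.211 at 1 equiv, and the north-east run alone reads 0.133 at 0.57 equiv. One scatter of 0.3 points added to the north-east isomer reading of 0.6 % lifts that run's ratio to 0.200, so I take one ratio for alpha and beta. The share of target is then one over one plus the ratio, 84.7 % in each flask, and my reckoning says neither wins.

The forecast differs, with alpha ahead at 93 % against 87 % for beta, in its words: “I lean to alpha, with low confidence”.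

The flask answers neither, with 85.2 % in alpha and 85.1 % in beta.

    reagent in the reaction phase ⇌ reagent in the second phase, rate k1*([reagent in the reaction phase] - [reagent in the second phase]/K1) per volume of the first phase (partition coefficient = 10.0, kL = 0.0450 /s)
    substrate + reagent in the reaction phase → target (k = 0.160 /M/s)
    target ⇌ isomer of the product (K = 0.180, k = 0.0230 /s)

In alpha the relaxation half-life of target and isomer of the product, 0.0766 min by that step alone, is short against the 4.0 min allowed, the mark of thermodynamic control. Put the ratio read off the runs to work: alpha's 1.79 % of target at 4.00 min calls for 0.324 % of isomer of the product, and alpha holds 0.312 %. The neighbour of alpha at 0.075 M has 3.77 % of target, which calls for 0.682 %, and that neighbour holds 0.658 %.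

(Readings and results were computed on assumed constants; noise was put on by code.)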